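The numbers in the tables stem from a simulated flask for substances that don't exist, and the scatter is random.

Easy one first: what does a run do once it flattens? It stops changing, so its plateau is the number to read.

| flask | starting material | first nucleophile | solid second nucleophile | temperature | remark | time |
|---|---|---|---|---|---|---|
| Monday's | 20 mM | 30 mM | 14 mM | 0 °C | run made earlier |  |
| Sunday's | 20 mM | 42 mM | 14 mM | 11 °C | run made earlier |  |
| Wednesday's | 20 mM | 66 mM | 14 mM | 0 °C | run made earlier |  |
| Thursday's | 20 mM | 30 mM | 7 mM | 11 °C | run made earlier |  |
| elm | 20 mM (fed, over 25 h) | 30.0 mM | 14.0 mM | 5 °C | all else is in the flask from the start; the feed brings no volume worth counting | 30 h |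
| alder | 20 mM | 30.0 mM (fed, over 25 h) | 14.0 mM | 5 °C | all else is in the flask from the start; the feed brings no volume worth counting | 30 h |
| maple | 20 mM (fed, over 25 h) | 30.0 mM | 14.0 mM |  | the addition at −35 °C, then warmed to 5 °C; the feed brings no volume worth counting | 30 h |
| birch | 20 mM | 30.0 mM | 14.0 mM | 5 °C | everything together at the start | 30 h |

- Monday's (time / h: target / %): 2.50: 18.8; 5.00: 24.1; 8.00: 26.4; 10.0: 24.9; 12.0: 27.0; 15.0: 25.4; 20.0: 22.7
- Sunday's (time / h: target / %): 2.00: 29.9; 3.00: 30.9; 4.00: 29.0; 6.00: 28.6; 10.0: 29.8; 15.0: 30.1; 25.0: 29.9
- Wednesday's (time / h: target / %): 2.00: 19.5; 3.00: 25.2; 4.00: 29.9; 6.00: 34.1; 10.0: 34.6; 15.0: 36.8; 25.0: 33.2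
- Thursday's (time / h: target / %): 2.00: 25.4; 4.00: 26.6; 6.00: 26.2; 12.0: 25.9; 25.0: 23.1

(scatter of a reading: 1 percentage point)

- the analysis behind the earlier runs scatters by 1 percentage point, standard deviation
- at the start none of the solid second nucleophile is in solution

* which flask leads in amount of target, in percent of the starting material charged ("all alike" within 1.5 percentage points) (elm / alder / maple / birch / all alike)
* how much target is there at the end, in percent of the starting material charged: elm
* how much target is there at the end, in percent of the starting material charged: alder
* how much target is there at the end, in percent of the starting material charged: maple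
* how much target is there at the end, in percent of the starting material charged: birch

**Which plateaus compare cleanly?** Monday's and Wednesday's share a temperature, 0 °C, and the solid. Monday's, with 30 mM of first nucleophile, holds about 25.9%. Wednesday's, with 66 mM, holds about 34.7%.

**And what do they say?** Twice the first nucleophile gave 1.34 times the target, so the curve bends. I read a competition: plateau = ceiling × first nucleophile / (first nucleophile + crossover). The crossover is the first nucleophile level at which the plateau stands midway to its ceiling, 25.8 mM, a selectivity written as a concentration. The ceiling comes out at 48.2%.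

**Two points fit any such curve. Where is the test?** Sunday's run, at 11 °C with 42 mM: the rule gives 29.9%, and its readings average 29.7%.

**Alder?** Wednesday's rise gives a time constant of 2.31 h, read at 0 °C; I keep it as the nearest reading. That is far shorter than the feed, so alder's starting material meets what has dripped in by then: 1.20 mM h⁻¹ times that time, 2.77 mM. The rule gives alder 4.68%.

**The others?** Elm and birch hold the whole first nucleophile charge, so I put both at Monday's plateau. Maple, if the cold stops the reaction, has 5.00 h warm, which gives 22.9%.

The forecast gave elm 24%, alder 23.5%, maple 25.5% and birch 23%, with maple leading, and took its equilibrium level to hold “whatever the feed order”.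

The flasks end at elm 20.5%, alder 4.21%, maple 20.5% and birch 24.4%, so birch leads.

    intermediate → solvolysis product (k = 94.0 h⁻¹, Ea = 68.0 kJ mol⁻¹)
    target ⇌ isomer of the product (K = 0.930, k = 0.230 h⁻¹, Ea = 86.0 kJ mol⁻¹, ΔH = −7.00 kJ mol⁻¹)
    first nucleophile + intermediate → target (k = 4400 M⁻¹ h⁻¹, Ea = 49.0 kJ mol⁻¹)
    second nucleophile + intermediate → other capture product (k = 8700 M⁻¹ h⁻¹, Ea = 49.0 kJ mol⁻¹)
    solid second nucleophile ⇌ second nucleophile, rate k5*(cs5 - [second nucleophile]) while solid is left; crystals form when [second nucleophile] > cs5 (solubility = 20.0 mM, k = 0.0930 h⁻¹)
    starting material → intermediate (k = 0.350 h⁻¹, Ea = 84.0 kJ mol⁻¹)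
    (constants at 5 °C)

Put back through the rule, alder's target stands for 2.47 mM of first nucleophile, against my 2.77 mM. Alder has come to rest: ten times the time leaves its target at 4.21%. Maple has not: over ten times the time its starting material goes from 17.3% to 0% and other capture product from 26.1% to 30.8%, while target goes from 20.5% to 19.8%.

Last, a neighbour flask is birch with 7.5 mM of first nucleophile. The rule gives 10.9%, and the computed flask gives 8.86%.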